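**Plan** (prostanoid numbering: ester carbon C1, ketone C9, chloro-alkene C10=C11, oxygen-bearing ring-fusion carbon C12, octenyl chain C13–C20)
1. Retrosynthesis: remove the two acetates, then the C10 chlorine and the C10=C11 unsaturation (latent as a C11 silyl ether), then cut C7–C8 and O–C6 of the oxolane; this leaves a C1–C7 cis-epoxy aldehyde and a C8–C20 α,β-epoxy cyclopentanone, whose C14=C15 alkene goes back to an allyl group.
2. Enabling feature: in the fused oxolane (O, C6, C7, C8, C12) the oxygen sits on C12, β to the C9 ketone through ring-fusion carbon C8, and C7 carries an oxygen β to the same ketone. O–C12–C8 is therefore the retron of a reductively opened keto-oxirane (O, C12, C8), C8–C7 an aldol retron, and O–C6 with C5–O an epoxide-opening retron.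
3. Forward order: the cyclopentane ring is bought; allyl is added at C12, the C8–C12 oxirane is installed and the chain is completed by Z-selective cross-metathesis. The oxirane is then expanded to the oxolane by insertion of C7–C6 of the aldehyde into its C8–O bond (C7–C8 first, then O–C6); chloro-enone formation and acetylation finish the route.
4. Stereochemistry: the C8/C12 oxirane follows from the single stereocentre of (R)-4-silyloxycyclopentenone (anti epoxidation; that centre is later expelled as silanol). C5/C6 come from Sharpless epoxidation of a Z-allylic alcohol, with C6 inverted on ring closure. C7 and C8 are set in the aldol (anti aldol of the ring E-enolate, Felkin addition, cis ring fusion enforced).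

Key step: step 8

Remark: (R)-4-(tert-butyldimethylsilyloxy)cyclopent-2-enone, methyl 7-hydroxyhept-5-ynoate and a cyclometalated Z-selective ruthenium metathesis catalyst are taken as commercial.

**Step 1**
Reactants: 1 (4R)-4-[(tert-butyldimethylsilyl)oxy]cyclopent-2-en-1-one; 2 allylmagnesium bromide
Product: 3 tert-butyldimethyl{[(1R,2R)-2-(prop-2-en-1-yl)-4-[(trimethylsilyl)oxy]cyclopent-3-en-1-yl]oxy}silane (trans)
Conditions: 2 (1.3 equiv), CuBr·SMe2 (1.3 equiv), TMSCl (2 equiv), THF, −78 °C
Reagents that add atoms: chlorotrimethylsilane C[Si](C)(C)Cl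
Why: Organocopper conjugate addition with chlorosilane trapping: the allylcopper reagent should add 1,4 anti to the C4 silyloxy group and TMSCl should capture the enolate regiospecifically as the silyl enol ether needed for step 2 (the new sp3 centre is erased there).

**Step 2**
Reactants: 3 the silyl enol ether
Product: 4 (4R)-4-[(tert-butyldimethylsilyl)oxy]-3-(prop-2-en-1-yl)cyclopent-2-en-1-one
Conditions: Pd(OAc)2 (1.0 equiv), MeCN, rt
Reagents that add atoms: none
Why: Saegusa–Ito oxidation: the Pd(II) enolate from the enol silane should undergo β-hydride elimination toward the allyl-bearing carbon, giving the enone with allyl on the β-carbon; no stereocentre is formed.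

**Step 3**
Reactants: 4 the β-allyl enone
Product: 5 (1S,4R,5R)-4-[(tert-butyldimethylsilyl)oxy]-5-(prop-2-en-1-yl)-6-oxabicyclo[3.1.0]hexan-2-one (oxirane anti to the silyloxy group)
Conditions: 30% H2O2, NaOH (cat.), MeOH, −10 to 0 °C
Reagents that add atoms: hydrogen peroxide OO
Why: Weitz–Scheffer nucleophilic epoxidation: hydroperoxide should add to the β-carbon from the face opposite the adjacent silyloxy group and the enolate then closes the oxirane, so both oxirane carbons (C8 and quaternary C12) are set by the single C11 stereocentre.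

**Step 4**
Reactants: 5 the allyl epoxy ketone; 6 hept-1-ene
Product: 7 (1S,4R,5R)-4-[(tert-butyldimethylsilyl)oxy]-5-[(2Z)-oct-2-en-1-yl]-6-oxabicyclo[3.1.0]hexan-2-one
Conditions: 6 (8 equiv), cyclometalated Ru nitrato catalyst (Grubbs Z-selective, 5 mol%), THF, 35 °C
Reagents that add atoms: none
Why: Z-selective olefin cross-metathesis of the terminal allyl group with excess hept-1-ene should give the (Z)-oct-2-enyl chain; ketone, oxirane and silyl ether are inert and no stereocentre changes.

**Step 5**
Reactants: 8 methyl 7-hydroxyhept-5-ynoate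
Product: 9 methyl (5Z)-7-hydroxyhept-5-enoate
Conditions: H2 (1 atm), Lindlar catalyst, quinoline, EtOAc, rt
Reagents that add atoms: none
Why: Lindlar semihydrogenation: syn addition of hydrogen on the poisoned palladium surface should give the (Z)-allylic alcohol without over-reduction.

**Step 6**
Reactants: 9 the (Z)-allylic alcohol
Product: 10 methyl 4-[(2R,3S)-3-(hydroxymethyl)oxiran-2-yl]butanoate (cis-epoxide)
Conditions: Ti(OiPr)4 (10 mol%), L-(+)-diethyl tartrate (12 mol%), t-BuOOH (2 equiv), 4 Å MS, CH2Cl2, −20 °C
Reagents that add atoms: tert-butyl hydroperoxide CC(C)(C)OO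
Why: Sharpless asymmetric epoxidation: the titanium–L-(+)-tartrate complex should deliver oxygen to one face of the Z-allylic alcohol, setting both oxirane carbons (C5 R, C6 S) by reagent control.

**Step 7**
Reactants: 10 the cis-epoxy alcohol
Product: 11 methyl 4-[(2R,3R)-3-formyloxiran-2-yl]butanoate (cis-epoxy aldehyde)
Conditions: Dess–Martin periodinane (1.2 equiv), NaHCO3, CH2Cl2, 0 °C; used at once
Reagents that add atoms: none
Why: Dess–Martin oxidation of the primary alcohol under buffered, non-epimerising conditions should give the cis-epoxy aldehyde with both oxirane centres intact (the C6 descriptor changes only because the priorities change).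

**Step 8**
Reactants: 7 the octenyl epoxy ketone; 11 the cis-epoxy aldehyde
Product: 14 methyl (5R)-5-[(2S,3S,3aS,6R,6aR)-6-[(tert-butyldimethylsilyl)oxy]-3-hydroxy-6a-[(2Z)-oct-2-en-1-yl]-4-oxohexahydro-2H-cyclopenta[b]furan-2-yl]-5-hydroxypentanoate, via samarium enolate alkoxide 12 (not isolated), via epoxy aldol adduct 13 (not isolated)
Conditions: SmI2 (2.1 equiv), THF, −78 °C; then 11 (1.05 equiv), −78 °C; then AcOH (2.5 equiv), CSA (0.2 equiv), −78 to 0 °C
Reagents that add atoms: none
Why: Proposed new method: two single-electron transfers from SmI2 to the ketone should cleave the α C8–O bond of the oxirane to give a regiospecific Sm(III) enolate that keeps the oxirane oxygen as the C12 alkoxide (12); the enolate adds to aldehyde 11 (C7–C8, giving 13) and, after protonation, the tertiary C12–OH opens the cis-epoxide at C6 with inversion (O–C6), so that C7–C6 is inserted into the former C8–O bond and the three-membered O–C12–C8 ring becomes the five-membered oxolane. The closest known reactions are the SmI2 opening of α,β-epoxy ketones to β-hydroxy ketones, samarium-enolate (Reformatsky-type) aldol additions and acid-catalysed epoxy-alcohol cyclisation; what is new is their union into one ring-expanding operation. The oxolane closes by 5-exo-tet attack of the tertiary alcohol on C6 of the epoxide (6-endo attack at C5 is stereoelectronically disfavoured), and no other ring is formed. C12 is carried over unchanged; C8 is set by aldehyde approach to the enolate face syn to the C12 O–Sm group and anti to the C13 chain and the C11 silyl ether (only this cis adduct can close); C7 is set by the closed Zimmerman–Traxler transition state of the ring E-enolate (anti aldol), reinforced by Felkin–Anh addition to the α-oxygenated aldehyde, whose weakly basic oxirane oxygen should chelate poorly; C6 is inverted and C5 retained from the Sharpless epoxide. The step needs SmI2 to be consumed by 7 before 11 is added (so the aldehyde and its epoxide are not reduced), enolate formation at C8 and not C10 (secured by the position of the oxirane), and an acidic quench at −78 °C without excess aldehyde to avoid Payne rearrangement and aldol–Tishchenko reduction.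

**Step 9**
Reactants: 14 the bicyclic diol
Product: 15 acetonide of 14 (2,2-dimethyl-1,3-dioxane spanning the C5 and C7 oxygens)
Conditions: 2,2-dimethoxypropane, PPTS (cat.), CH2Cl2, rt
Reagents that add atoms: 2,2-dimethoxypropane COC(C)(C)OC
Why: Acid-catalysed transketalisation should tie the two secondary hydroxyls, which are cis on the oxolane, into a six-membered acetonide that protects them for the enolate chemistry; ketone, silyl ether and ester are untouched.

**Step 10**
Reactants: 15 the acetonide
Product: 17 chloro-enone acetonide, via α-chloro ketone acetonide 16 (not isolated)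
Conditions: LiHMDS (1.05 equiv), THF, −78 °C; NCS, −78 °C; then DBU, −78 to 0 °C
Reagents that add atoms: N-chlorosuccinimide O=C1CCC(=O)N1Cl
Why: Kinetic enolate chlorination followed by E1cB elimination: LiHMDS should deprotonate the unhindered C10 methylene and not the ring-fusion C8–H, NCS chlorinates the enolate, and DBU removes the acidified C10–H with loss of the β-silyloxy group to give the 2-chloro-enone; the C10 and C11 centres disappear.

**Step 11**
Reactants: 17 the chloro-enone acetonide
Product: 18 methyl (5R)-5-[(2S,3S,3aS,6aR)-5-chloro-3-hydroxy-6a-[(2Z)-oct-2-en-1-yl]-4-oxo-3,3a,4,6a-tetrahydro-2H-cyclopenta[b]furan-2-yl]-5-hydroxypentanoate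
Conditions: AcOH–H2O–THF (3:1:1), 40 °C
Reagents that add atoms: none
Why: Acid-catalysed hydrolysis of the isopropylidene acetal should free the two secondary alcohols; the β-hydroxy ketone and methyl ester tolerate dilute acetic acid.

**Step 12**
Reactants: 18 the diol
Product: 19 methyl (5R)-5-acetoxy-5-[(2S,3S,3aS,6aR)-3-acetoxy-5-chloro-6a-[(2Z)-oct-2-en-1-yl]-4-oxo-3,3a,4,6a-tetrahydro-2H-cyclopenta[b]furan-2-yl]pentanoate (target)
Conditions: Ac2O, pyridine, CH2Cl2, 0 °C
Reagents that add atoms: acetic anhydride CC(=O)OC(C)=O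
Why: Esterification of the two secondary alcohols with acetic anhydride/pyridine at low temperature should give the target without touching a stereocentre (there is no other free hydroxyl).

**Compound list**

1 | (4R)-4-[(tert-butyldimethylsilyl)oxy]cyclopent-2-en-1-one | O=C1C=C[C@H](O[Si](C)(C)C(C)(C)C)C1 | starting material
2 | allylmagnesium bromide | C=CC[Mg]Br | starting material
3 | tert-butyldimethyl{[(1R,2R)-2-(prop-2-en-1-yl)-4-[(trimethylsilyl)oxy]cyclopent-3-en-1-yl]oxy}silane | C=CC[C@@H]1C=C(O[Si](C)(C)C)C[C@H]1O[Si](C)(C)C(C)(C)C | intermediate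
4 | (4R)-4-[(tert-butyldimethylsilyl)oxy]-3-(prop-2-en-1-yl)cyclopent-2-en-1-one | C=CCC1=CC(=O)C[C@H]1O[Si](C)(C)C(C)(C)C | intermediate
5 | (1S,4R,5R)-4-[(tert-butyldimethylsilyl)oxy]-5-(prop-2-en-1-yl)-6-oxabicyclo[3.1.0]hexan-2-one | C=CC[C@@]12O[C@@H]1C(=O)C[C@H]2O[Si](C)(C)C(C)(C)C | intermediate
6 | hept-1-ene | C=CCCCCC | starting material
7 | (1S,4R,5R)-4-[(tert-butyldimethylsilyl)oxy]-5-[(2Z)-oct-2-en-1-yl]-6-oxabicyclo[3.1.0]hexan-2-one | CCCCC/C=C\C[C@@]12O[C@@H]1C(=O)C[C@H]2O[Si](C)(C)C(C)(C)C | intermediate
8 | methyl 7-hydroxyhept-5-ynoate | COC(=O)CCCC#CCO | starting material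
9 | methyl (5Z)-7-hydroxyhept-5-enoate | COC(=O)CCC/C=C\CO | intermediate
10 | methyl 4-[(2R,3S)-3-(hydroxymethyl)oxiran-2-yl]butanoate | OC[C@@H]1O[C@@H]1CCCC(=O)OC | intermediate
11 | methyl 4-[(2R,3R)-3-formyloxiran-2-yl]butanoate | O=C[C@@H]1O[C@@H]1CCCC(=O)OC | intermediate
12 | samarium enolate alkoxide: bis(diiodosamarium) C9 enolate / C12 alkoxide formed by C8–O cleavage of the oxirane of 7 | CCCCC/C=C\C[C@]1(O[Sm](I)I)[C@H](O[Si](C)(C)C(C)(C)C)CC(O[Sm](I)I)=C1 | intermediate
13 | epoxy aldol adduct: methyl 4-[(2R,3S)-3-{(S)-[(1S,2R,3R)-3-[(tert-butyldimethylsilyl)oxy]-2-hydroxy-2-[(2Z)-oct-2-en-1-yl]-5-oxocyclopentyl](hydroxy)methyl}oxiran-2-yl]butanoate (anti,anti; tertiary C12–OH, C7–OH, intact cis-epoxide) | CCCCC/C=C\C[C@]1(O)[C@H](O[Si](C)(C)C(C)(C)C)CC(=O)[C@H]1[C@H](O)[C@@H]2O[C@@H]2CCCC(=O)OC | intermediate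
14 | methyl (5R)-5-[(2S,3S,3aS,6R,6aR)-6-[(tert-butyldimethylsilyl)oxy]-3-hydroxy-6a-[(2Z)-oct-2-en-1-yl]-4-oxohexahydro-2H-cyclopenta[b]furan-2-yl]-5-hydroxypentanoate | CCCCC/C=C\C[C@]12[C@H](O[Si](C)(C)C(C)(C)C)CC(=O)[C@H]1[C@H](O)[C@H]([C@@H](CCCC(=O)OC)O)O2 | intermediate
15 | acetonide of 14 (2,2-dimethyl-1,3-dioxane across the C5 and C7 oxygens, cis-fused to the oxolane) | CCCCC/C=C\C[C@]12[C@H](O[Si](C)(C)C(C)(C)C)CC(=O)[C@H]1[C@@H]3OC(C)(C)O[C@H](CCCC(=O)OC)[C@@H]3O2 | intermediate
16 | α-chloro ketone acetonide: 15 bearing chlorine at C10, anti to the C11 silyloxy group | CCCCC/C=C\C[C@]12[C@H](O[Si](C)(C)C(C)(C)C)[C@@H](Cl)C(=O)[C@H]1[C@@H]3OC(C)(C)O[C@H](CCCC(=O)OC)[C@@H]3O2 | intermediate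
17 | chloro-enone acetonide: C10-chloro C10=C11 enone with the C5/C7 acetonide still in place | CCCCC/C=C\C[C@]12C=C(Cl)C(=O)[C@H]1[C@@H]3OC(C)(C)O[C@H](CCCC(=O)OC)[C@@H]3O2 | intermediate
18 | methyl (5R)-5-[(2S,3S,3aS,6aR)-5-chloro-3-hydroxy-6a-[(2Z)-oct-2-en-1-yl]-4-oxo-3,3a,4,6a-tetrahydro-2H-cyclopenta[b]furan-2-yl]-5-hydroxypentanoate | CCCCC/C=C\C[C@]12C=C(Cl)C(=O)[C@H]1[C@H](O)[C@H]([C@@H](CCCC(=O)OC)O)O2 | intermediate
19 | methyl (5R)-5-acetoxy-5-[(2S,3S,3aS,6aR)-3-acetoxy-5-chloro-6a-[(2Z)-oct-2-en-1-yl]-4-oxo-3,3a,4,6a-tetrahydro-2H-cyclopenta[b]furan-2-yl]pentanoate | CCCCC/C=C\C[C@]12C=C(Cl)C(=O)[C@H]1[C@H](OC(C)=O)[C@H]([C@@H](CCCC(=O)OC)OC(C)=O)O2 | target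

**Step count and risks**

Total steps: 12. Longest linear sequence: 9 (steps 1–4 and 8–12).

Steps most likely to fail:

1. Step 8. Possible failures are attack on the wrong enolate face at C8, chelation-controlled (syn) addition to the epoxy aldehyde under Sm(III), aldol–Tishchenko reduction of the ketone, retro-aldol cleavage, or Payne rearrangement before ring closure. The fallback sets out from 7 and uses three established operations. SmI2 reduction of 7 with silylation of the resulting enolate and alkoxide (TMSCl, Et3N) should give the bis-trimethylsilyl compound (TMS enol ether and tertiary TMS ether) F1. Methyllithium cleaves the enol silane to the regiodefined lithium enolate, which adds to 11 at −78 °C through a closed, non-chelating transition state to give the aldol adduct as its tertiary TMS ether F2. CSA in methanol–CH2Cl2 removes the TMS ether and effects the 5-exo epoxide opening, returning to 14.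

2. Step 10. Possible failures are enolisation toward the ring-fusion carbon with β-elimination of the C7 oxygen or retro-oxa-Michael opening of the oxolane, loss of silanolate before chlorination, or over-chlorination. The fallback sets out from 15 and introduces chlorine by the classical epoxy-ketone route. Buffered TBAF should give the β-hydroxy ketone acetonide F3; MsCl/Et3N dehydrates it to the chlorine-free enone acetonide F4; H2O2/NaOH gives the C10–C11 keto-epoxide F5. HCl in wet methanol then opens the oxirane at C10 with chloride, dehydrates the chlorohydrin and cleaves the acetonide, returning to 18.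

3. Step 3. Possible failures are base-induced loss of silanolate after α′-enolisation of the γ-silyloxy enone, migration of the allyl double bond into conjugation, or slow hydroperoxide addition to the β,β-disubstituted enone. The fallback sets out from 4 and avoids basic peroxide. Luche reduction (hydride anti to the silyloxy group) should give the cis-allylic alcohol (1S,4R)-4-[(tert-butyldimethylsilyl)oxy]-3-(prop-2-en-1-yl)cyclopent-2-en-1-ol F6; TESCl/imidazole gives its triethylsilyl ether F7; mCPBA epoxidises the ring alkene anti to both silyloxy groups to give the epoxide F8. PPTS in methanol removes the triethylsilyl group selectively to give the epoxy alcohol F9, and Dess–Martin oxidation of the secondary alcohol returns to 5.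

**Further compounds**

F1 | step 8 | bis-TMS derivative of the enolate–alkoxide from 7 (TMS enol ether, tertiary TMS ether) | CCCCC/C=C\C[C@]1(O[Si](C)(C)C)[C@H](O[Si](C)(C)C(C)(C)C)CC(O[Si](C)(C)C)=C1
F2 | step 8 | aldol adduct 13 as its tertiary TMS ether | CCCCC/C=C\C[C@]1(O[Si](C)(C)C)[C@H](O[Si](C)(C)C(C)(C)C)CC(=O)[C@H]1[C@H](O)[C@@H]2O[C@@H]2CCCC(=O)OC
F3 | step 10 | C11 alcohol from desilylation of 15 (β-hydroxy ketone acetonide) | CCCCC/C=C\C[C@]12[C@H](O)CC(=O)[C@H]1[C@@H]3OC(C)(C)O[C@H](CCCC(=O)OC)[C@@H]3O2
F4 | step 10 | chlorine-free enone acetonide | CCCCC/C=C\C[C@]12C=CC(=O)[C@H]1[C@@H]3OC(C)(C)O[C@H](CCCC(=O)OC)[C@@H]3O2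
F5 | step 10 | C10–C11 keto-epoxide of F4 (oxirane on the convex face) | CCCCC/C=C\C[C@]12[C@@H]4O[C@@H]4C(=O)[C@H]1[C@@H]3OC(C)(C)O[C@H](CCCC(=O)OC)[C@@H]3O2
F6 | step 3 | (1S,4R)-4-[(tert-butyldimethylsilyl)oxy]-3-(prop-2-en-1-yl)cyclopent-2-en-1-ol | C=CCC1=C[C@@H](O)C[C@H]1O[Si](C)(C)C(C)(C)C
F7 | step 3 | triethylsilyl ether of F6 | C=CCC1=C[C@@H](O[Si](CC)(CC)CC)C[C@H]1O[Si](C)(C)C(C)(C)C
F8 | step 3 | epoxide of F7, oxirane anti to both silyloxy groups | C=CC[C@@]12O[C@@H]1[C@@H](O[Si](CC)(CC)CC)C[C@H]2O[Si](C)(C)C(C)(C)C
F9 | step 3 | epoxy alcohol from F8 after removal of the triethylsilyl group | C=CC[C@@]12O[C@@H]1[C@@H](O)C[C@H]2O[Si](C)(C)C(C)(C)C
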